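**Retrosynthetic overview**
1. The target differs from its 5,7-bis-TBS ether only by O–Si cleavage.
2. Key disconnection: rings C and D are both opened at a C–O bond (O1–C2 and O–C2''). This leads to one chalcone with an (E)-3,7-dimethylocta-3,6-dienyl chain ortho to the ring B phenol. In the forward direction, an oxa-Michael closure and then an oxidative Wacker-type closure in the same flask set both stereocentres and create the diene.
3. The chalcone comes from an aldol condensation of a ring A acetophenone and a ring B aldehyde.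
4. The ring A piece comes from phloroacetophenone and prenol. A para-Claisen–Cope shift puts the prenyl group para to the phenol that becomes O1, which gives the 6-prenyl pattern. The ring B piece comes from 3-bromo-4,5-dihydroxybenzaldehyde and (E)-β-ocimene by hydroboration and B-alkyl Suzuki coupling.
5. Ring order: A and B are bought as arenes. C and then D form in one operation (step 7).

Assumption: the sense of induction of the cinchona squaramide (2S needed) and of iPr-BOXAX (2''S needed) is not assigned in advance and is checked on the first run (both alkaloid series and both ligand enantiomers are options); (E)-β-ocimene is used as fractionated material of at least 95 % E.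

**Step 1**
Reactants: 1 2,4,6-trihydroxyacetophenone
Product: 2 1-[2-hydroxy-4,6-bis(tert-butyldimethylsilyloxy)phenyl]ethanone
Conditions: TBSCl (2.05 equiv), imidazole (4.5 equiv), DMF, 0 °C to rt
Reagents that add atoms: tert-butyldimethylsilyl chloride, CC(C)(C)[Si](C)(C)Cl
Why: Chemoselective silyl ether formation, in which two phenols react while the third is held in the six-membered hydrogen bond to the acetyl C=O and stays free; no stereocentre is formed.

**Step 2**
Reactants: 2 1-[2-hydroxy-4,6-bis(tert-butyldimethylsilyloxy)phenyl]ethanone; 3 3-methylbut-2-en-1-ol (prenol)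
Product: 4 1-[2-(3-methylbut-2-enyloxy)-4,6-bis(tert-butyldimethylsilyloxy)phenyl]ethanone
Conditions: PPh3 (1.3 equiv), DIAD (1.3 equiv), THF, 0 °C to rt
Reagents that add atoms: none
Why: Mitsunobu etherification alkylates the remaining chelated phenol under neutral conditions that spare the aryl silyl ethers, which a carbonate/prenyl bromide alkylation would not.

**Step 3**
Reactants: 4 1-[2-(3-methylbut-2-enyloxy)-4,6-bis(tert-butyldimethylsilyloxy)phenyl]ethanone
Product: 6 1-[6-hydroxy-3-(3-methylbut-2-enyl)-2,4-bis(tert-butyldimethylsilyloxy)phenyl]ethanone, via ortho-dienone 5 (not isolated)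
Conditions: PhNEt2, 200 °C (sealed tube, Ar), 3 h
Reagents that add atoms: none
Why: Aromatic para-Claisen–Cope cascade, in which a [3,3] shift to the only free ortho carbon gives dienone 5, whose crowded reverse-prenyl group moves on by a Cope [3,3] shift to the para carbon before tautomerisation, so a normal prenyl group ends up between the two silyloxy groups and exactly the phenol that becomes O1 is freed (6-prenyl, not 8-prenyl).

**Step 4**
Reactants: 7 (E)-β-ocimene, (3E)-3,7-dimethylocta-1,3,6-triene; 8 3-bromo-4,5-dihydroxybenzaldehyde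
Product: 10 3-[(3E)-3,7-dimethylocta-3,6-dienyl]-4,5-dihydroxybenzaldehyde, via B-alkyl-9-BBN borane 9 (not isolated)
Conditions: 9-BBN (1.05 equiv), THF, 0 °C to rt; then 8, Pd(OAc)2 (3 mol %), SPhos (6 mol %), K3PO4 (4 equiv, degassed aq), THF/DMF, 50 °C; non-oxidative work-up
Reagents that add atoms: none
Why: Hydroboration/B-alkyl Suzuki–Miyaura coupling, in which 9-BBN adds anti-Markovnikov only to the monosubstituted vinyl terminus (trisubstituted alkenes react orders of magnitude more slowly) and the primary alkylborane 9 couples to the aryl bromide while the E-alkene and the aldehyde stay intact.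

**Step 5**
Reactants: 10 3-[(3E)-3,7-dimethylocta-3,6-dienyl]-4,5-dihydroxybenzaldehyde
Product: 11 3-[(3E)-3,7-dimethylocta-3,6-dienyl]-4,5-bis(triethylsilyloxy)benzaldehyde
Conditions: TESCl (2.4 equiv), imidazole (5 equiv), CH2Cl2, 0 °C
Reagents that add atoms: triethylsilyl chloride, CC[Si](Cl)(CC)CC
Why: Standard silyl ether formation; the acid-labile TES groups mask the acidic catechol for step 6 and for the organocatalytic stage of step 7 and can later be removed in the presence of TBS.

**Step 6**
Reactants: 6 1-[6-hydroxy-3-(3-methylbut-2-enyl)-2,4-bis(tert-butyldimethylsilyloxy)phenyl]ethanone; 11 3-[(3E)-3,7-dimethylocta-3,6-dienyl]-4,5-bis(triethylsilyloxy)benzaldehyde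
Product: 15 (E)-1-[6-hydroxy-3-(3-methylbut-2-enyl)-2,4-bis(tert-butyldimethylsilyloxy)phenyl]-3-{3-[(3E)-3,7-dimethylocta-3,6-dienyl]-4,5-bis(triethylsilyloxy)phenyl}prop-2-en-1-one, via bis-TMS enol silane 12 (not isolated), via silyl aldol adduct 13 (not isolated), via O-TMS chalcone 14 (not isolated)
Conditions: TMSOTf (3.5 equiv), i-Pr2NEt (4 equiv), CH2Cl2, 0 °C to rt; DBU (1.5 equiv), rt; pH 5 citrate buffer/MeOH, 0 °C
Reagents that add atoms: none
Why: One-pot soft enolisation/Mukaiyama aldol addition/dehydrosilyloxylation, in which TMSOTf–amine converts 6 into 12, TMSOTf activates aldehyde 11 for the addition to 13, DBU-induced E1cB loss of silanolate gives the (E)-enone 14, and the buffered work-up hydrolyses only the very labile aryl O–TMS bond, so no hydroxide that would strip TES or TBS is ever present.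

**Step 7 (key step)**
Reactants: 15 the chalcone of step 6
Product: 18 (2S)-5,7-bis(tert-butyldimethylsilyloxy)-2-{(2S)-8-hydroxy-2-methyl-2-[(1E)-4-methylpenta-1,3-dienyl]chroman-6-yl}-6-(3-methylbut-2-enyl)chroman-4-one, via TES-protected (S)-flavanone 16 (not isolated), via catechol (S)-flavanone 17 (not isolated)
Conditions: (a) 9-amino(9-deoxy)-epi-hydroquinidine or -epi-hydroquinine 3,5-bis(trifluoromethyl)phenyl squaramide (10 mol %, whichever series gives (S)-16), 4 Å MS, toluene, −10 °C, 48–72 h; (b) same flask: CF3CO2H (30 mol %), MeOH (toluene/MeOH 5:1), rt, 2 h; (c) same flask: Pd(OCOCF3)2 (10 mol %), iPr-BOXAX (20 mol %, the diastereomer with the same descriptor at the binaphthyl axis and the oxazoline centres, of the handedness required for 2''S), p-benzoquinone (1.5 equiv), 35 °C, 24 h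
Reagents that add atoms: none
Why: Proposed new method: two known reaction types are telescoped so that both heterocycles and both stereocentres arise in one flask – first the bifunctional squaramide (quinuclidine as general base for the only free phenol, squaramide N–H bonds on the enone C=O) closes ring C by an enantioselective 6-endo intramolecular oxa-Michael addition and sets C2 as S (closest known type: cinchona thiourea/squaramide-catalysed chalcone-to-flavanone cyclisation), then CF3CO2H protonates the alkaloid (which stops retro-Michael racemisation and keeps its nitrogens off the metal) and methanolyses only the aryl TES ethers, and the cationic divalent palladium–BOXAX complex binds one face of the E-trisubstituted alkene, the ortho phenol adds 6-exo at the methyl-bearing carbon to set the quaternary centre as S, and β-hydride elimination towards the doubly allylic CH2 unveils the (E)-diene while benzoquinone reoxidises zerovalent palladium (closest known type: enantioselective Wacker-type cyclisation of 2-(alk-3-enyl)phenols to 2-methyl-2-vinylchromans); ring C has to close first because afterwards no chelating 2'-hydroxyaryl ketone is left to block the metal, and the prenyl group is safe because both flanking oxygens carry TBS.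

**Step 8**
Reactants: 18 the bis-TBS ether of step 7
Product: 19 (2S)-5,7-dihydroxy-2-{(2S)-8-hydroxy-2-methyl-2-[(1E)-4-methylpenta-1,3-dienyl]chroman-6-yl}-6-(3-methylbut-2-enyl)chroman-4-one (CNP0294970.1)
Conditions: KHF2 (5 equiv), MeOH/THF, rt
Reagents that add atoms: none
Why: Fluoride-driven cleavage of phenolic silyl ethers in a weakly acidic, base-free medium, so neither retro-oxa-Michael racemisation at C2 nor ionisation of the tertiary dienylic aryl ether of ring D can occur and both stereocentres are kept.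

**Compound list**
1 | 2,4,6-trihydroxyacetophenone | CC(=O)c1c(O)cc(O)cc1O | starting material
2 | 1-[2-hydroxy-4,6-bis(tert-butyldimethylsilyloxy)phenyl]ethanone | CC(=O)c1c(O)cc(O[Si](C)(C)C(C)(C)C)cc1O[Si](C)(C)C(C)(C)C | intermediate
3 | 3-methylbut-2-en-1-ol (prenol) | CC(C)=CCO | starting material
4 | 1-[2-(3-methylbut-2-enyloxy)-4,6-bis(tert-butyldimethylsilyloxy)phenyl]ethanone | CC(=O)c1c(OCC=C(C)C)cc(O[Si](C)(C)C(C)(C)C)cc1O[Si](C)(C)C(C)(C)C | intermediate
5 | racemic 2-acetyl-3,5-bis(tert-butyldimethylsilyloxy)-6-(2-methylbut-3-en-2-yl)cyclohexa-2,4-dien-1-one (ortho-dienone) | CC(=O)C1=C(O[Si](C)(C)C(C)(C)C)C=C(O[Si](C)(C)C(C)(C)C)C(C(C)(C)C=C)C1=O | intermediate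
6 | 1-[6-hydroxy-3-(3-methylbut-2-enyl)-2,4-bis(tert-butyldimethylsilyloxy)phenyl]ethanone | CC(=O)c1c(O)cc(O[Si](C)(C)C(C)(C)C)c(CC=C(C)C)c1O[Si](C)(C)C(C)(C)C | intermediate
7 | (E)-β-ocimene, (3E)-3,7-dimethylocta-1,3,6-triene | C=C/C(C)=C/CC=C(C)C | starting material
8 | 3-bromo-4,5-dihydroxybenzaldehyde | O=Cc1cc(O)c(O)c(Br)c1 | starting material
9 | 9-[(3E)-3,7-dimethylocta-3,6-dienyl]-9-borabicyclo[3.3.1]nonane | CC(C)=CC/C=C(C)/CCB1C2CCCC1CCC2 | intermediate
10 | 3-[(3E)-3,7-dimethylocta-3,6-dienyl]-4,5-dihydroxybenzaldehyde | CC(C)=CC/C=C(C)/CCc1cc(C=O)cc(O)c1O | intermediate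
11 | 3-[(3E)-3,7-dimethylocta-3,6-dienyl]-4,5-bis(triethylsilyloxy)benzaldehyde | CC(C)=CC/C=C(C)/CCc1cc(C=O)cc(O[Si](CC)(CC)CC)c1O[Si](CC)(CC)CC | intermediate
12 | bis-TMS enol silane of 6 (aryl O-TMS, 1-(trimethylsilyloxy)vinyl) | C=C(O[Si](C)(C)C)c1c(O[Si](C)(C)C)cc(O[Si](C)(C)C(C)(C)C)c(CC=C(C)C)c1O[Si](C)(C)C(C)(C)C | intermediate
13 | racemic β-(trimethylsilyloxy) ketone (silyl aldol adduct, 2'-O-TMS) | CC(C)=CC/C=C(C)/CCc1cc(C(CC(=O)c2c(O[Si](C)(C)C)cc(O[Si](C)(C)C(C)(C)C)c(CC=C(C)C)c2O[Si](C)(C)C(C)(C)C)O[Si](C)(C)C)cc(O[Si](CC)(CC)CC)c1O[Si](CC)(CC)CC | intermediate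
14 | 2'-O-TMS ether of chalcone 15 | CC(C)=CC/C=C(C)/CCc1cc(/C=C/C(=O)c2c(O[Si](C)(C)C)cc(O[Si](C)(C)C(C)(C)C)c(CC=C(C)C)c2O[Si](C)(C)C(C)(C)C)cc(O[Si](CC)(CC)CC)c1O[Si](CC)(CC)CC | intermediate
15 | (E)-chalcone with free 2'-OH, 4',6'-bis-OTBS, 5'-prenyl, 3,4-bis-OTES and 5-[(3E)-3,7-dimethylocta-3,6-dienyl] | CC(C)=CC/C=C(C)/CCc1cc(/C=C/C(=O)c2c(O)cc(O[Si](C)(C)C(C)(C)C)c(CC=C(C)C)c2O[Si](C)(C)C(C)(C)C)cc(O[Si](CC)(CC)CC)c1O[Si](CC)(CC)CC | intermediate
16 | (2S)-2-{3-[(3E)-3,7-dimethylocta-3,6-dienyl]-4,5-bis(triethylsilyloxy)phenyl}-5,7-bis(tert-butyldimethylsilyloxy)-6-(3-methylbut-2-enyl)chroman-4-one | CC(C)=CC/C=C(C)/CCc2cc([C@@H]3CC(=O)c4c(cc(O[Si](C)(C)C(C)(C)C)c(CC=C(C)C)c4O[Si](C)(C)C(C)(C)C)O3)cc(O[Si](CC)(CC)CC)c2O[Si](CC)(CC)CC | intermediate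
17 | (2S)-2-{3-[(3E)-3,7-dimethylocta-3,6-dienyl]-4,5-dihydroxyphenyl}-5,7-bis(tert-butyldimethylsilyloxy)-6-(3-methylbut-2-enyl)chroman-4-one | CC(C)=CC/C=C(C)/CCc2cc([C@@H]3CC(=O)c4c(cc(O[Si](C)(C)C(C)(C)C)c(CC=C(C)C)c4O[Si](C)(C)C(C)(C)C)O3)cc(O)c2O | intermediate
18 | (2S)-5,7-bis(tert-butyldimethylsilyloxy)-2-{(2S)-8-hydroxy-2-methyl-2-[(1E)-4-methylpenta-1,3-dienyl]chroman-6-yl}-6-(3-methylbut-2-enyl)chroman-4-one | CC(C)=C/C=C/[C@]1(C)CCc2cc([C@@H]3CC(=O)c4c(cc(O[Si](C)(C)C(C)(C)C)c(CC=C(C)C)c4O[Si](C)(C)C(C)(C)C)O3)cc(O)c2O1 | intermediate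
19 | (2S)-5,7-dihydroxy-2-{(2S)-8-hydroxy-2-methyl-2-[(1E)-4-methylpenta-1,3-dienyl]chroman-6-yl}-6-(3-methylbut-2-enyl)chroman-4-one (CNP0294970.1) | CC(C)=C/C=C/[C@]1(C)CCc2cc([C@@H]3CC(=O)c4c(cc(O)c(CC=C(C)C)c4O)O3)cc(O)c2O1 | target

**Totals**
Total step count: 8.
Longest linear sequence: 6 (steps 1, 2, 3, 6, 7, 8).

**Three steps most likely to fail**

Step 7 (double cyclisation). There are three risks:
- The unactivated, electron-rich chalcone may close slowly, reversibly or with modest ee.
- The free catechol, the leftover alkaloid or the product diene may interfere with the palladium/benzoquinone stage.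
- The acid may touch the 5-O-TBS group or ring D.

The fallback closes ring C by substitution instead of conjugate addition. It sets out from 6 and 11. Enol silane 12 is prepared separately (TMSOTf, Et3N). It is added to 11 under a chiral boron Lewis acid (N-tosyltryptophan-derived B-butyl oxazaborolidinone, antipode chosen for the R alcohol, EtCN, −78 °C; asymmetric Mukaiyama aldol). After citrate work-up this gives the (R)-β-hydroxy ketone F1. An intramolecular Mitsunobu etherification (PPh3, DIAD, toluene, 0 °C) inverts the carbinol centre. The fallback comes back to the route at the (S)-flavanone 16, now isolated and free of alkaloid, and stages (b) and (c) are run on it.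

Step 4 (coupling on the free bromocatechol). There are three risks:
- Oxidative addition into the electron-rich ortho-bromophenoxide may be slow.
- The catecholate may chelate palladium.
- β-Hydride elimination may return ocimene.

The fallback is a base-free Negishi coupling on a silylated bromide. It sets out from 9 and 8. Borane 9 is oxidised (NaBO3·4H2O) to (E)-isogeraniol F2. This is converted (I2, PPh3, imidazole) into (3E)-1-iodo-3,7-dimethylocta-3,6-diene F3, and zinc is inserted (Zn dust, LiCl, THF) to give the alkylzinc iodide F4. In parallel, 8 is silylated (TESCl, imidazole) to 3-bromo-4,5-bis(triethylsilyloxy)benzaldehyde F5. Coupling of F4 and F5 (Pd(OAc)2, SPhos, THF, rt) comes back to the route directly at 11, and 10 is skipped.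

Step 6 (soft-enolisation condensation). There are two risks:
- A second enol silane may add to the ionisable, electron-rich benzylic silyl ether.
- Silyl groups may scramble.

The fallback uses a hard enolate and a separate dehydration. It sets out from 6 and 11. The dilithium phenoxide-enolate of 6 (LiN(SiMe3)2, 2.1 equiv, THF, −78 °C) adds to 11. The mixture is quenched cold with AcOH, so that no hydroxide forms, to give the racemic β-hydroxy ketone F6. This is dehydrated with MsCl/Et3N (CH2Cl2, −20 °C to rt), and the fallback comes back to the route at chalcone 15.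

**Further compounds**
F1 | step 7 | (3R)-3-{3-[(3E)-3,7-dimethylocta-3,6-dienyl]-4,5-bis(triethylsilyloxy)phenyl}-3-hydroxy-1-[6-hydroxy-3-(3-methylbut-2-enyl)-2,4-bis(tert-butyldimethylsilyloxy)phenyl]propan-1-one | CC(C)=CC/C=C(C)/CCc1cc([C@H](O)CC(=O)c2c(O)cc(O[Si](C)(C)C(C)(C)C)c(CC=C(C)C)c2O[Si](C)(C)C(C)(C)C)cc(O[Si](CC)(CC)CC)c1O[Si](CC)(CC)CC
F2 | step 4 | (3E)-3,7-dimethylocta-3,6-dien-1-ol ((E)-isogeraniol) | CC(C)=CC/C=C(C)/CCO
F3 | step 4 | (3E)-1-iodo-3,7-dimethylocta-3,6-diene | CC(C)=CC/C=C(C)/CCI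
F4 | step 4 | [(3E)-3,7-dimethylocta-3,6-dienyl]zinc iodide | CC(C)=CC/C=C(C)/CC[Zn]I
F5 | step 4 | 3-bromo-4,5-bis(triethylsilyloxy)benzaldehyde | O=Cc1cc(O[Si](CC)(CC)CC)c(O[Si](CC)(CC)CC)c(Br)c1
F6 | step 6 | racemic 3-{3-[(3E)-3,7-dimethylocta-3,6-dienyl]-4,5-bis(triethylsilyloxy)phenyl}-3-hydroxy-1-[6-hydroxy-3-(3-methylbut-2-enyl)-2,4-bis(tert-butyldimethylsilyloxy)phenyl]propan-1-one | CC(C)=CC/C=C(C)/CCc1cc(C(O)CC(=O)c2c(O)cc(O[Si](C)(C)C(C)(C)C)c(CC=C(C)C)c2O[Si](C)(C)C(C)(C)C)cc(O[Si](CC)(CC)CC)c1O[Si](CC)(CC)CC
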